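**Retrosynthetic overview**
1. The only disconnection is the C3–Br bond, made last by electrophilic bromination at C3, the most nucleophilic position of the indole.
2. The precursor, 4,6-dibromo-1H-indole, already carries both bromines on the benzene ring, so no regiochemistry has to be set there.
3. No ring is formed in the route; the indole bicycle (benzene ring fused to pyrrole ring) is bought intact.

Assumption: the target is achiral (no stereocentre), so the "single enantiomer" requirement is met trivially; 4,6-dibromo-1H-indole is taken as a catalogue building block.

**Route**

Step 1
Reactants: 1 4,6-dibromo-1H-indole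
Product: 2 3,4,6-tribromo-1H-indole
Conditions: NBS (1.05 equiv, added portionwise), DMF, 0 °C → rt, dark, 1 h; then ice-water / aq. Na2S2O3, filter or extract
Reagents that add atoms: N-bromosuccinimide, O=C1CCC(=O)N1Br
Why: Electrophilic aromatic substitution (NBS bromination of an indole) occurs at C3, the enamine-like carbon of the pyrrole ring, while the dibrominated benzene ring is deactivated and one equivalent at 0 °C stops before C2 reacts; no stereocentre is formed.

**Compound list**
1 | 4,6-dibromo-1H-indole | Brc1cc(Br)c2cc[nH]c2c1 | starting material
2 | 3,4,6-tribromo-1H-indole | Brc1cc(Br)c2c(Br)c[nH]c2c1 | target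

**Summary**
Total step count: 1
Longest linear sequence: 1 step

**Steps most likely to fail**
The route has only one step, so step 1 is the single entry.

Step 1 risks:
- over-bromination at C2 to the 2,3,4,6-tetrabromide;
- slow attack at C3 because of the peri 4-bromine;
- loss of the free N–H 3-bromoindole to acid, light or silica during purification.

Fallback for step 1 (protect nitrogen, then brominate, then deprotect): setting out from 1, deprotonation with NaH in THF at 0 °C and silylation with triisopropylsilyl chloride gives 4,6-dibromo-1-(triisopropylsilyl)-1H-indole F1. Bromination of this with NBS in THF at −78 °C → rt gives 3,4,6-tribromo-1-(triisopropylsilyl)-1H-indole F2. The bulky silyl group shields N1 and C2, so only C3 reacts, and the silylated compounds are stable and easy to chromatograph. Brief treatment of F2 with Bu4NF in THF at 0 °C removes the silyl group and comes back to the route at 2.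

**Further compounds**
F1 | step 1 | 4,6-dibromo-1-(triisopropylsilyl)-1H-indole | CC(C)[Si](C(C)C)(C(C)C)n1ccc2c(Br)cc(Br)cc21
F2 | step 1 | 3,4,6-tribromo-1-(triisopropylsilyl)-1H-indole | CC(C)[Si](C(C)C)(C(C)C)n1cc(Br)c2c(Br)cc(Br)cc21
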